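**Plan**

- Retrosynthesis: a phenol silyl ether is removed last. Before that the side chain (numbered C1′ on C2 of the chroman to C33′) is cut at C12′–C13′ into an alkenyl bromide (chroman plus C1′–C12′) and a primary alkyl bromide (C13′–C33′).
- This bond joins two carbons that can both be electrophiles: C12′ is the methyl-bearing sp2 carbon of the 11′E olefin and C13′ a primary homoallylic CH2 of the 1,5-diene repeat. Both lie more than ten bonds from C2 of the pyran ring and from C24′, so a nickel-catalysed reductive C–Br/C–Br union can run beside the free C24′ carbinol.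
- Alkenyl bromide, further cuts: C12′–Br with C11′–H (hydrozirconation of a methyl alkyne), C9′–C10′ (allylic bromide plus propyne dianion), O1–C8a of the pyran ring (closure of a quinone carbinol) and C4–C4a (B-alkyl Suzuki coupling of (S)-nerolidol with an aryl bromide).
- Alkyl bromide, further cuts: C13′–C14′ (Wittig methylenation, then hydroboration and bromination) and C21′–C22′ (copper alkynylation of an allylic bromide made from geranyl acetate, then trans reduction to the 22′E olefin).
- Forward: farnesol gives one (S)-configured C15 propargylic carbinol. Branch a attaches the benzene ring, closes the pyran ring and grows the chain to C12′; branch b grows the chain to C13′; the branches are joined at C12′–C13′ and the phenol is set free.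
- Stereochemistry: C2 and C24′ (both S) are the same carbinol carbon, set once by Sharpless epoxidation of farnesol and carried on with its C–O bond unbroken. The E olefins are bought (farnesol, geranyl acetate) or made by E-selective SeO2 oxidation, trans-hydroalumination and syn-hydrozirconation.

Key step: step 22

Remark: read from the SMILES, C2 of the chroman is S (the mirror image of the natural tocotrienol series) and C24′ is S, so one (S)-carbinol serves both centres; (2E,6E)-farnesol, geranyl acetate and 1,4-dimethoxy-2,3-dimethylbenzene are taken as bought.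

**Route**

Step 1
Reactants: 1 (2E,6E)-farnesol
Product: 2 [(2S,3S)-3-[(3E)-4,8-dimethylnona-3,7-dien-1-yl]-3-methyloxiran-2-yl]methanol
Conditions: Ti(OiPr)4 (5 mol%), L-(+)-diethyl tartrate (6 mol%), t-BuOOH (2 equiv), 4 Å molecular sieves, CH2Cl2, −20 °C
Reagents that add atoms: tert-butyl hydroperoxide CC(C)(C)OO
Why: Katsuki–Sharpless asymmetric epoxidation: only the 2,3-olefin carries the directing allylic hydroxyl, and the titanium L-(+)-tartrate complex delivers oxygen to the face that gives the (2S,3S)-epoxide of an E-allylic alcohol, which fixes the carbinol carbon that later becomes both C2 and C24′.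

Step 2
Reactants: 2 [(2S,3S)-3-[(3E)-4,8-dimethylnona-3,7-dien-1-yl]-3-methyloxiran-2-yl]methanol
Product: 3 (2S,3R)-3-(chloromethyl)-2-[(3E)-4,8-dimethylnona-3,7-dien-1-yl]-2-methyloxirane
Conditions: PPh3, CCl4, NaHCO3, reflux
Reagents that add atoms: carbon tetrachloride ClC(Cl)(Cl)Cl
Why: Appel chlorination replaces the primary hydroxyl by SN2 displacement at CH2 under buffered neutral conditions, so the trisubstituted oxirane and both its centres are untouched (the descriptor at the CH carbon changes by priority only).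

Step 3
Reactants: 3 (2S,3R)-3-(chloromethyl)-2-[(3E)-4,8-dimethylnona-3,7-dien-1-yl]-2-methyloxirane
Product: 4 (3S,6E)-3,7,11-trimethyldodeca-6,10-dien-1-yn-3-ol
Conditions: n-BuLi (3.5 equiv), THF, −78 to −30 °C; then aq. NH4Cl
Reagents that add atoms: none
Why: base-induced double elimination of a 2,3-epoxy chloride to a propargylic alcohol: lithiation next to chlorine opens the oxirane at the CH–O bond and a second dehydrochlorination gives the alkyne, and since the C–O bond at the quaternary carbon is never broken the carbinol keeps its S configuration.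

Step 4
Reactants: 4 (3S,6E)-3,7,11-trimethyldodeca-6,10-dien-1-yn-3-ol
Product: 5 (3S,6E)-3,7,11-trimethyldodeca-1,6,10-trien-3-ol ((S)-nerolidol)
Conditions: H2 (1 atm), Pd/CaCO3 poisoned with Pb(OAc)2 (Lindlar catalyst), quinoline, hexane, 20 °C
Reagents that add atoms: none
Why: Lindlar semihydrogenation stops at the vinyl group because the poisoned palladium surface binds the terminal alkyne far better than the alkene and does not reduce trisubstituted olefins; no stereocentre is touched.

Step 5
Reactants: 6 1,4-dimethoxy-2,3-dimethylbenzene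
Product: 7 1-bromo-2,5-dimethoxy-3,4-dimethylbenzene
Conditions: NBS (1.0 equiv), MeCN, 20 °C
Reagents that add atoms: N-bromosuccinimide O=C1CCC(=O)N1Br
Why: electrophilic aromatic bromination of a doubly activated ring whose two free positions are equivalent, so one equivalent of NBS should give a single monobromide.

Step 6
Reactants: 5 (3S,6E)-3,7,11-trimethyldodeca-1,6,10-trien-3-ol; 7 1-bromo-2,5-dimethoxy-3,4-dimethylbenzene
Product: 9 (3S,6E)-1-(2,5-dimethoxy-3,4-dimethylphenyl)-3,7,11-trimethyldodeca-6,10-dien-3-ol, via B-alkyl-9-BBN borane 8 (not isolated)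
Conditions: 9-BBN (1.3 equiv), THF, 0 to 20 °C; then 7, Pd(OAc)2 (5 mol%), SPhos (10 mol%), aq. K3PO4, THF, 60 °C
Reagents that add atoms: none
Why: hydroboration/B-alkyl Suzuki–Miyaura coupling: 9-BBN adds only to the monosubstituted vinyl group with boron on the terminal carbon, and the primary alkyl group is transferred to the aryl bromide under palladium/biarylphosphine catalysis to form the future C4–C4a bond, the carbinol centre taking no part.

Step 7
Reactants: 9 (3S,6E)-1-(2,5-dimethoxy-3,4-dimethylphenyl)-3,7,11-trimethyldodeca-6,10-dien-3-ol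
Product: 10 5-[(3S,6E)-3-hydroxy-3,7,11-trimethyldodeca-6,10-dien-1-yl]-2,3-dimethylcyclohexa-2,5-diene-1,4-dione
Conditions: (NH4)2Ce(NO3)6 (2.5 equiv), MeCN/H2O, 0 °C
Reagents that add atoms: water O
Why: oxidative demethylation of a hydroquinone dimethyl ether: two one-electron oxidations of the electron-rich ring and attack of water release two molecules of methanol and give the para-quinone, while isolated trisubstituted olefins and the tertiary alcohol are not oxidised at 0 °C.

Step 8
Reactants: 10 5-[(3S,6E)-3-hydroxy-3,7,11-trimethyldodeca-6,10-dien-1-yl]-2,3-dimethylcyclohexa-2,5-diene-1,4-dione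
Product: 12 (2S)-2-[(3E)-4,8-dimethylnona-3,7-dien-1-yl]-2,7,8-trimethyl-3,4-dihydro-2H-chromen-6-ol, via hydroquinone 11 (not isolated)
Conditions: Na2S2O4, Et2O/H2O, 20 °C; then p-TsOH·H2O (10 mol%), toluene, 50 °C, Ar
Reagents that add atoms: none
Why: reductive cyclisation of a (3-hydroxy-3-methylalkyl)quinone, the classical closure of tocopherylquinones: the pyran ring closes 6-exo-trig by attack of the carbinol oxygen on the quinoid carbon C8a (a trace of quinone carries the redox chain) with loss of the former quinone oxygen as water, so O1 is the carbinol oxygen and C2 keeps the S configuration.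

Step 9
Reactants: 12 (2S)-2-[(3E)-4,8-dimethylnona-3,7-dien-1-yl]-2,7,8-trimethyl-3,4-dihydro-2H-chromen-6-ol
Product: 13 tert-butyl-[[(2S)-2-[(3E)-4,8-dimethylnona-3,7-dien-1-yl]-2,7,8-trimethyl-3,4-dihydro-2H-chromen-6-yl]oxy]dimethylsilane
Conditions: TBSCl, imidazole, DMF, 20 °C
Reagents that add atoms: tert-butyldimethylsilyl chloride CC(C)(C)[Si](C)(C)Cl
Why: silylation of the phenol masks the acidic, radical-trapping chromanol hydroxyl for the organolithium, zirconium hydride and nickel steps that follow.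

Step 10
Reactants: 13 tert-butyl-[[(2S)-2-[(3E)-4,8-dimethylnona-3,7-dien-1-yl]-2,7,8-trimethyl-3,4-dihydro-2H-chromen-6-yl]oxy]dimethylsilane
Product: 14 (2E,6E)-9-[(2S)-6-[tert-butyl(dimethyl)silyl]oxy-2,7,8-trimethyl-3,4-dihydro-2H-chromen-2-yl]-2,6-dimethylnona-2,6-dien-1-ol
Conditions: SeO2 (0.5 equiv), t-BuOOH (3 equiv), salicylic acid (0.1 equiv), CH2Cl2, 0 to 20 °C, stopped at partial conversion
Reagents that add atoms: selenium dioxide O=[Se]=O; tert-butyl hydroperoxide CC(C)(C)OO (renews SeO2)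
Why: SeO2 allylic oxidation (ene reaction, then [2,3]-sigmatropic shift) takes place at the more accessible terminal isopropylidene olefin and there at the E-methyl group, which should give the E-allylic alcohol at C9′.

Step 11
Reactants: 14 (2E,6E)-9-[(2S)-6-[tert-butyl(dimethyl)silyl]oxy-2,7,8-trimethyl-3,4-dihydro-2H-chromen-2-yl]-2,6-dimethylnona-2,6-dien-1-ol
Product: 15 [[(2S)-2-[(3E,7E)-9-bromo-4,8-dimethylnona-3,7-dien-1-yl]-2,7,8-trimethyl-3,4-dihydro-2H-chromen-6-yl]oxy](tert-butyl)dimethylsilane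
Conditions: CBr4, PPh3, CH2Cl2, 0 °C
Reagents that add atoms: carbon tetrabromide BrC(Br)(Br)Br
Why: Appel bromination of the primary allylic alcohol by SN2 displacement at CH2, which at 0 °C should proceed without allylic transposition or loss of the aryl silyl ether.

Step 12
Reactants: 15 [[(2S)-2-[(3E,7E)-9-bromo-4,8-dimethylnona-3,7-dien-1-yl]-2,7,8-trimethyl-3,4-dihydro-2H-chromen-6-yl]oxy](tert-butyl)dimethylsilane
Product: 17 tert-butyl-[[(2S)-2-[(3E,7E)-4,8-dimethyltrideca-3,7-dien-11-yn-1-yl]-2,7,8-trimethyl-3,4-dihydro-2H-chromen-6-yl]oxy]dimethylsilane, via lithium acetylide 16 (not isolated)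
Conditions: propyne, n-BuLi (2 equiv per propyne), TMEDA, Et2O/hexane, −78 to 0 °C; then 15, THF, −78 to 0 °C; then MeI, 0 to 20 °C
Reagents that add atoms: propyne CC#C; iodomethane CI
Why: propargylation of an allylic bromide with 1,3-dilithiopropyne: the sp3 carbanion is the more nucleophilic end and displaces the primary allylic bromide (SN2, forming C9′–C10′), and the lithium acetylide that remains is methylated in the same flask to the methyl alkyne.

Step 13
Reactants: 17 tert-butyl-[[(2S)-2-[(3E,7E)-4,8-dimethyltrideca-3,7-dien-11-yn-1-yl]-2,7,8-trimethyl-3,4-dihydro-2H-chromen-6-yl]oxy]dimethylsilane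
Product: 19 [[(2S)-2-[(3E,7E,11E)-12-bromo-4,8-dimethyltrideca-3,7,11-trien-1-yl]-2,7,8-trimethyl-3,4-dihydro-2H-chromen-6-yl]oxy](tert-butyl)dimethylsilane, via alkenylzirconocene chloride 18 (not isolated)
Conditions: Cp2Zr(H)Cl (1.5 equiv), THF, 45 °C; then NBS, 0 °C
Reagents that add atoms: N-bromosuccinimide O=C1CCC(=O)N1Br
Why: hydrozirconation/bromination: Zr–H adds syn, the slight excess of hydride equilibrates zirconium onto the less hindered methyl-bearing carbon C12′, and NBS cleaves the C–Zr bond with retention, which should give the (11′E)-12′-bromide.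

Step 14
Reactants: 20 geranyl acetate
Product: 21 (2E,6E)-8-hydroxy-3,7-dimethylocta-2,6-dien-1-yl acetate
Conditions: SeO2 (0.3 equiv), t-BuOOH (3 equiv), salicylic acid (0.1 equiv), CH2Cl2, 20 °C
Reagents that add atoms: selenium dioxide O=[Se]=O; tert-butyl hydroperoxide CC(C)(C)OO (renews SeO2)
Why: SeO2 allylic oxidation: the 2,3-olefin is deactivated by the allylic acetate, so the ene reaction occurs at the terminal olefin and at its E-methyl group, giving the E-allylic alcohol.

Step 15
Reactants: 21 (2E,6E)-8-hydroxy-3,7-dimethylocta-2,6-dien-1-yl acetate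
Product: 22 (2E,6E)-8-bromo-3,7-dimethylocta-2,6-dien-1-yl acetate
Conditions: CBr4, PPh3, CH2Cl2, 0 °C
Reagents that add atoms: carbon tetrabromide BrC(Br)(Br)Br
Why: Appel bromination of the primary allylic alcohol by SN2 displacement, the allylic acetate at the other end being inert.

Step 16
Reactants: 4 (3S,6E)-3,7,11-trimethyldodeca-6,10-dien-1-yn-3-ol; 22 (2E,6E)-8-bromo-3,7-dimethylocta-2,6-dien-1-yl acetate
Product: 23 (2E,6E,11S,14E)-11-hydroxy-3,7,11,15,19-pentamethylicosa-2,6,14,18-tetraen-9-yn-1-yl acetate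
Conditions: CuI (1 equiv), K2CO3, NaI, DMF, 20 °C
Reagents that add atoms: none
Why: copper-mediated coupling of a terminal alkyne with an allylic bromide: the alkyne C–H is cuprated in the flask and the C21′–C22′ bond forms at the unhindered CH2 end of the allylic bromide, the allylic acetate and the free tertiary alcohol being inert under these mild carbonate conditions.

Step 17
Reactants: 23 (2E,6E,11S,14E)-11-hydroxy-3,7,11,15,19-pentamethylicosa-2,6,14,18-tetraen-9-yn-1-yl acetate
Product: 24 (2E,6E,9E,11S,14E)-3,7,11,15,19-pentamethylicosa-2,6,9,14,18-pentaene-1,11-diol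
Conditions: NaAlH2(OCH2CH2OMe)2 (4 equiv), THF, 0 to 40 °C; then aq. Rochelle salt
Reagents that add atoms: none
Why: hydroxyl-directed trans-hydroalumination of the propargylic alcohol followed by protonolysis gives the E-disubstituted olefin (22′E), isolated olefins are inert to the hydride, and the acetate is cleaved to the primary allylic alcohol in the same operation.

Step 18
Reactants: 24 (2E,6E,9E,11S,14E)-3,7,11,15,19-pentamethylicosa-2,6,9,14,18-pentaene-1,11-diol
Product: 25 (2E,6E,9E,11S,14E)-11-hydroxy-3,7,11,15,19-pentamethylicosa-2,6,9,14,18-pentaenal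
Conditions: MnO2 (activated, excess), CH2Cl2, 20 °C
Reagents that add atoms: none
Why: MnO2 oxidises only the primary allylic alcohol (the tertiary allylic alcohol has no carbinol hydrogen) and should give the E-enal without isomerisation.

Step 19
Reactants: 25 (2E,6E,9E,11S,14E)-11-hydroxy-3,7,11,15,19-pentamethylicosa-2,6,9,14,18-pentaenal
Product: 26 (6E,10S,11E,14E,18E)-2,6,10,14,18-pentamethylhenicosa-2,6,11,14,18,20-hexaen-10-ol
Conditions: Ph3PCH3Br, KOtBu (2.5 equiv of ylide), THF, 0 °C
Reagents that add atoms: methyltriphenylphosphonium bromide [Br-].C[P+](c1ccccc1)(c1ccccc1)c1ccccc1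
Why: Wittig methylenation with the non-stabilised ylide turns the enal into the terminal 1,3-diene and brings in C13′; the excess ylide covers the free tertiary hydroxyl and the 15′E olefin is not affected.

Step 20
Reactants: 26 (6E,10S,11E,14E,18E)-2,6,10,14,18-pentamethylhenicosa-2,6,11,14,18,20-hexaen-10-ol
Product: 28 (3E,7E,10E,12S,15E)-4,8,12,16,20-pentamethylhenicosa-3,7,10,15,19-pentaene-1,12-diol, via B-alkyl-9-BBN borane 27 (not isolated)
Conditions: 9-BBN (1.3 equiv), THF, 0 to 20 °C; then NaOH, H2O2, 0 °C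
Reagents that add atoms: hydrogen peroxide OO
Why: hydroboration–oxidation: 9-BBN adds to the unsubstituted end of the conjugated diene (boron on C13′) much faster than to the trisubstituted olefins or the hindered 1,2-disubstituted olefin, and alkaline peroxide gives the primary homoallylic alcohol.

Step 21
Reactants: 28 (3E,7E,10E,12S,15E)-4,8,12,16,20-pentamethylhenicosa-3,7,10,15,19-pentaene-1,12-diol
Product: 29 (6E,10S,11E,14E,18E)-21-bromo-2,6,10,14,18-pentamethylhenicosa-2,6,11,14,18-pentaen-10-ol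
Conditions: CBr4, PPh3, 2,6-lutidine, CH2Cl2, 0 °C
Reagents that add atoms: carbon tetrabromide BrC(Br)(Br)Br
Why: Appel bromination of the primary alcohol; the hindered tertiary allylic alcohol does not form the alkoxyphosphonium ion at 0 °C, and the base keeps the medium free of acid.

Step 22
Reactants: 29 (6E,10S,11E,14E,18E)-21-bromo-2,6,10,14,18-pentamethylhenicosa-2,6,11,14,18-pentaen-10-ol; 19 [[(2S)-2-[(3E,7E,11E)-12-bromo-4,8-dimethyltrideca-3,7,11-trien-1-yl]-2,7,8-trimethyl-3,4-dihydro-2H-chromen-6-yl]oxy](tert-butyl)dimethylsilane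
Product: 30 tert-butyl-[[(2S)-2-[(3E,7E,11E,15E,19E,22E,24S,27E)-24-hydroxy-4,8,12,16,20,24,28,32-octamethyltritriaconta-3,7,11,15,19,22,27,31-octaen-1-yl]-2,7,8-trimethyl-3,4-dihydro-2H-chromen-6-yl]oxy]dimethylsilane
Conditions: NiBr2(dme) (5 mol%), 2,2′-bipyridine (5 mol%), Mn powder (2 equiv), NaI (0.25 equiv), DMPU, 25 °C, Ar; 29 (1.2 equiv)
Reagents that add atoms: none
Why: Nickel-catalysed reductive cross-electrophile coupling: zerovalent nickel inserts into the C(sp2)–Br bond of 19 with retention, monovalent nickel abstracts bromine from 29 to give the primary C13′ radical, the radical is captured by the alkenyl nickel bromide (divalent nickel), and reductive elimination from trivalent nickel forms C12′–C13′ while Mn returns nickel to the zerovalent state. The closest known reaction type is the nickel/bipyridine/Mn coupling of alkenyl bromides with primary alkyl bromides. No ring is closed and no stereocentre is formed; C2 and C24′ lie more than ten bonds from the reacting carbons and are untouched. The step needs cross- over homo-coupling, which the two different activation modes secure (two-electron insertion at the alkenyl bromide, one-electron halogen abstraction at the alkyl bromide), and retention of the 11′E geometry, which the configurationally stable σ-alkenyl nickel species secures. The 15′E olefin next to the radical should survive because 3-exo closure of a homoallyl radical is slow and reversible compared with capture by nickel. The free tertiary allylic alcohol and the aryl silyl ether are inert to Mn and low-valent nickel at 25 °C, so the union needs no further protection.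

Step 23
Reactants: 30 tert-butyl-[[(2S)-2-[(3E,7E,11E,15E,19E,22E,24S,27E)-24-hydroxy-4,8,12,16,20,24,28,32-octamethyltritriaconta-3,7,11,15,19,22,27,31-octaen-1-yl]-2,7,8-trimethyl-3,4-dihydro-2H-chromen-6-yl]oxy]dimethylsilane
Product: 31 (2S)-2-[(3E,7E,11E,15E,19E,22E,24S,27E)-24-hydroxy-4,8,12,16,20,24,28,32-octamethyltritriaconta-3,7,11,15,19,22,27,31-octaen-1-yl]-2,7,8-trimethyl-3,4-dihydro-2H-chromen-6-ol
Conditions: Bu4NF (1.2 equiv), AcOH (1.2 equiv), THF, 0 °C, Ar
Reagents that add atoms: none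
Why: fluoride cleavage of the aryl silyl ether, driven by Si–F bond formation and buffered with AcOH so that the chromanol is not left as a phenoxide in air; the tertiary allylic alcohol and the polyene are untouched.

**Compound list**

1 | (2E,6E)-farnesol | CC(C)=CCC/C(C)=C/CC/C(C)=C/CO | starting material
2 | [(2S,3S)-3-[(3E)-4,8-dimethylnona-3,7-dien-1-yl]-3-methyloxiran-2-yl]methanol | CC(C)=CCC/C(C)=C/CC[C@]1(C)O[C@H]1CO | intermediate
3 | (2S,3R)-3-(chloromethyl)-2-[(3E)-4,8-dimethylnona-3,7-dien-1-yl]-2-methyloxirane | CC(C)=CCC/C(C)=C/CC[C@]1(C)O[C@H]1CCl | intermediate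
4 | (3S,6E)-3,7,11-trimethyldodeca-6,10-dien-1-yn-3-ol | CC(C)=CCC/C(C)=C/CC[C@](C)(O)C#C | intermediate
5 | (3S,6E)-3,7,11-trimethyldodeca-1,6,10-trien-3-ol | CC(C)=CCC/C(C)=C/CC[C@](C)(O)C=C | intermediate
6 | 1,4-dimethoxy-2,3-dimethylbenzene | COc1ccc(OC)c(C)c1C | starting material
7 | 1-bromo-2,5-dimethoxy-3,4-dimethylbenzene | COc1cc(Br)c(OC)c(C)c1C | intermediate
8 | 9-[(3R,6E)-3-hydroxy-3,7,11-trimethyldodeca-6,10-dien-1-yl]-9-borabicyclo[3.3.1]nonane (same spatial arrangement as 5; descriptor changed by priority) | CC(C)=CCC/C(C)=C/CC[C@](C)(O)CCB1C2CCCC1CCC2 | intermediate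
9 | (3S,6E)-1-(2,5-dimethoxy-3,4-dimethylphenyl)-3,7,11-trimethyldodeca-6,10-dien-3-ol | CC(C)=CCC/C(C)=C/CC[C@](C)(O)CCc1cc(OC)c(C)c(C)c1OC | intermediate
10 | 5-[(3S,6E)-3-hydroxy-3,7,11-trimethyldodeca-6,10-dien-1-yl]-2,3-dimethylcyclohexa-2,5-diene-1,4-dione | CC(C)=CCC/C(C)=C/CC[C@](C)(O)CCC1=CC(=O)C(C)=C(C)C1=O | intermediate
11 | 5-[(3S,6E)-3-hydroxy-3,7,11-trimethyldodeca-6,10-dien-1-yl]-2,3-dimethylbenzene-1,4-diol | CC(C)=CCC/C(C)=C/CC[C@](C)(O)CCc1cc(O)c(C)c(C)c1O | intermediate
12 | (2S)-2-[(3E)-4,8-dimethylnona-3,7-dien-1-yl]-2,7,8-trimethyl-3,4-dihydro-2H-chromen-6-ol | CC(C)=CCC/C(C)=C/CC[C@@]1(C)CCc2cc(O)c(C)c(C)c2O1 | intermediate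
13 | tert-butyl-[[(2S)-2-[(3E)-4,8-dimethylnona-3,7-dien-1-yl]-2,7,8-trimethyl-3,4-dihydro-2H-chromen-6-yl]oxy]dimethylsilane | CC(C)=CCC/C(C)=C/CC[C@@]1(C)CCc2cc(O[Si](C)(C)C(C)(C)C)c(C)c(C)c2O1 | intermediate
14 | (2E,6E)-9-[(2S)-6-[tert-butyl(dimethyl)silyl]oxy-2,7,8-trimethyl-3,4-dihydro-2H-chromen-2-yl]-2,6-dimethylnona-2,6-dien-1-ol | OC/C(C)=C/CC/C(C)=C/CC[C@@]1(C)CCc2cc(O[Si](C)(C)C(C)(C)C)c(C)c(C)c2O1 | intermediate
15 | [[(2S)-2-[(3E,7E)-9-bromo-4,8-dimethylnona-3,7-dien-1-yl]-2,7,8-trimethyl-3,4-dihydro-2H-chromen-6-yl]oxy](tert-butyl)dimethylsilane | BrC/C(C)=C/CC/C(C)=C/CC[C@@]1(C)CCc2cc(O[Si](C)(C)C(C)(C)C)c(C)c(C)c2O1 | intermediate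
16 | lithium (5E,9E)-12-[(2S)-6-[tert-butyl(dimethyl)silyl]oxy-2,7,8-trimethyl-3,4-dihydro-2H-chromen-2-yl]-5,9-dimethyldodeca-5,9-dien-1-yn-1-ide | [Li]C#CCC/C(C)=C/CC/C(C)=C/CC[C@@]1(C)CCc2cc(O[Si](C)(C)C(C)(C)C)c(C)c(C)c2O1 | intermediate
17 | tert-butyl-[[(2S)-2-[(3E,7E)-4,8-dimethyltrideca-3,7-dien-11-yn-1-yl]-2,7,8-trimethyl-3,4-dihydro-2H-chromen-6-yl]oxy]dimethylsilane | CC#CCC/C(C)=C/CC/C(C)=C/CC[C@@]1(C)CCc2cc(O[Si](C)(C)C(C)(C)C)c(C)c(C)c2O1 | intermediate
18 | chloridobis(cyclopentadienyl)[(2E,6E,10E)-13-[(2S)-6-[tert-butyl(dimethyl)silyl]oxy-2,7,8-trimethyl-3,4-dihydro-2H-chromen-2-yl]-6,10-dimethyltrideca-2,6,10-trien-2-yl]zirconium | C/C(=C\CC/C(C)=C/CC/C(C)=C/CC[C@@]1(C)CCc2cc(O[Si](C)(C)C(C)(C)C)c(C)c(C)c2O1)[Zr](Cl)(C1C=CC=C1)C1C=CC=C1 | intermediate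
19 | [[(2S)-2-[(3E,7E,11E)-12-bromo-4,8-dimethyltrideca-3,7,11-trien-1-yl]-2,7,8-trimethyl-3,4-dihydro-2H-chromen-6-yl]oxy](tert-butyl)dimethylsilane | Br/C(C)=C/CC/C(C)=C/CC/C(C)=C/CC[C@@]1(C)CCc2cc(O[Si](C)(C)C(C)(C)C)c(C)c(C)c2O1 | intermediate
20 | geranyl acetate, (2E)-3,7-dimethylocta-2,6-dien-1-yl acetate | CC(C)=CCC/C(C)=C/COC(C)=O | starting material
21 | (2E,6E)-8-hydroxy-3,7-dimethylocta-2,6-dien-1-yl acetate | OC/C(C)=C/CC/C(C)=C/COC(C)=O | intermediate
22 | (2E,6E)-8-bromo-3,7-dimethylocta-2,6-dien-1-yl acetate | BrC/C(C)=C/CC/C(C)=C/COC(C)=O | intermediate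
23 | (2E,6E,11S,14E)-11-hydroxy-3,7,11,15,19-pentamethylicosa-2,6,14,18-tetraen-9-yn-1-yl acetate | CC(C)=CCC/C(C)=C/CC[C@](C)(O)C#CC/C(C)=C/CC/C(C)=C/COC(C)=O | intermediate
24 | (2E,6E,9E,11S,14E)-3,7,11,15,19-pentamethylicosa-2,6,9,14,18-pentaene-1,11-diol | CC(C)=CCC/C(C)=C/CC[C@](C)(O)/C=C/C/C(C)=C/CC/C(C)=C/CO | intermediate
25 | (2E,6E,9E,11S,14E)-11-hydroxy-3,7,11,15,19-pentamethylicosa-2,6,9,14,18-pentaenal | CC(C)=CCC/C(C)=C/CC[C@](C)(O)/C=C/C/C(C)=C/CC/C(C)=C/C=O | intermediate
26 | (6E,10S,11E,14E,18E)-2,6,10,14,18-pentamethylhenicosa-2,6,11,14,18,20-hexaen-10-ol | CC(C)=CCC/C(C)=C/CC[C@](C)(O)/C=C/C/C(C)=C/CC/C(C)=C/C=C | intermediate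
27 | 9-[(3E,7E,10E,12S,15E)-12-hydroxy-4,8,12,16,20-pentamethylhenicosa-3,7,10,15,19-pentaen-1-yl]-9-borabicyclo[3.3.1]nonane | CC(C)=CCC/C(C)=C/CC[C@](C)(O)/C=C/C/C(C)=C/CC/C(C)=C/CCB1C2CCCC1CCC2 | intermediate
28 | (3E,7E,10E,12S,15E)-4,8,12,16,20-pentamethylhenicosa-3,7,10,15,19-pentaene-1,12-diol | CC(C)=CCC/C(C)=C/CC[C@](C)(O)/C=C/C/C(C)=C/CC/C(C)=C/CCO | intermediate
29 | (6E,10S,11E,14E,18E)-21-bromo-2,6,10,14,18-pentamethylhenicosa-2,6,11,14,18-pentaen-10-ol | CC(C)=CCC/C(C)=C/CC[C@](C)(O)/C=C/C/C(C)=C/CC/C(C)=C/CCBr | intermediate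
30 | tert-butyl-[[(2S)-2-[(3E,7E,11E,15E,19E,22E,24S,27E)-24-hydroxy-4,8,12,16,20,24,28,32-octamethyltritriaconta-3,7,11,15,19,22,27,31-octaen-1-yl]-2,7,8-trimethyl-3,4-dihydro-2H-chromen-6-yl]oxy]dimethylsilane | CC(C)=CCC/C(C)=C/CC[C@](C)(O)/C=C/C/C(C)=C/CC/C(C)=C/CC/C(C)=C/CC/C(C)=C/CC/C(C)=C/CC[C@@]1(C)CCc2cc(O[Si](C)(C)C(C)(C)C)c(C)c(C)c2O1 | intermediate
31 | (2S)-2-[(3E,7E,11E,15E,19E,22E,24S,27E)-24-hydroxy-4,8,12,16,20,24,28,32-octamethyltritriaconta-3,7,11,15,19,22,27,31-octaen-1-yl]-2,7,8-trimethyl-3,4-dihydro-2H-chromen-6-ol | CC(C)=CCC/C(C)=C/CC[C@](C)(O)/C=C/C/C(C)=C/CC/C(C)=C/CC/C(C)=C/CC/C(C)=C/CC/C(C)=C/CC[C@@]1(C)CCc2cc(O)c(C)c(C)c2O1 | target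

**Count and risks**

Total steps: 23. Longest linear sequence: 14 steps (steps 1–4, 6–13, 22, 23).

Step 22. What may go wrong: homo-coupling of either bromide, simple reduction of the alkyl bromide, or partial E/Z scrambling at C15′ through reversible ring closure of the C13′ radical. The fallback avoids radicals altogether and sets out from diene 26 and alkenyl bromide 19. Diene 26 would be hydroborated with 9-BBN (THF, 0 to 20 °C) to borane 27, which would be coupled directly with 19 in a B-alkyl Suzuki–Miyaura reaction (Pd(dppf)Cl2, AsPh3, Cs2CO3, DMF/THF/H2O, 20 °C). It comes back to the route at 30 and makes no compound outside the list (entry F0).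

Step 13. What may go wrong: incomplete regiocontrol of the Zr–H addition, so that part of the zirconium (and then the bromine) ends on C11′ and a regioisomer that cannot be separated is carried into the union. The fallback fixes the regiochemistry with silicon and sets out from 15. The lithium acetylide 16 of step 12 would be trapped with Me3SiCl instead of MeI to give the silyl alkyne F1. trans-Hydroalumination with i-Bu2AlH in heptane (50 °C) would place aluminium only on the silicon-bearing carbon and give the α-silyl alkenylalane F2. MeLi and then MeI would methylate that carbon with retention to the vinylsilane F3, and NIS (MeCN, 0 °C) would replace silicon by iodine with retention to give the (11′E)-12′-iodide F4. F4 would then be coupled with 29 under the conditions of step 22, so the fallback comes back to the route at 30.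

Step 8. What may go wrong: partial loss of configuration at C2 if the tertiary carbinol ionises before the ring closes, or acid-induced cyclisation of the side-chain olefins. The fallback closes the ring before the reduction and sets out from quinone 10. Trimethyl orthoformate, MeOH and camphorsulfonic acid (cat., 20 °C) would close the pyran ring at the quinone level to the mixed methyl ketal F5, in which the C2–O bond has never been broken. Ascorbic acid (aq. THF, 20 °C) would then reduce the ketal to chromanol 12, where the route is rejoined.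

**Further compounds**

F0 | step 22 | none | none
F1 | step 13 | tert-butyl-[[(2S)-2-[(3E,7E)-4,8-dimethyl-12-(trimethylsilyl)dodeca-3,7-dien-11-yn-1-yl]-2,7,8-trimethyl-3,4-dihydro-2H-chromen-6-yl]oxy]dimethylsilane | C[Si](C)(C)C#CCC/C(C)=C/CC/C(C)=C/CC[C@@]1(C)CCc2cc(O[Si](C)(C)C(C)(C)C)c(C)c(C)c2O1
F2 | step 13 | [(1E,5E,9E)-12-[(2S)-6-[tert-butyl(dimethyl)silyl]oxy-2,7,8-trimethyl-3,4-dihydro-2H-chromen-2-yl]-5,9-dimethyl-1-(trimethylsilyl)dodeca-1,5,9-trien-1-yl]bis(2-methylpropyl)alumane | CC(C)C[Al](CC(C)C)/C(=C\CC/C(C)=C/CC/C(C)=C/CC[C@@]1(C)CCc2cc(O[Si](C)(C)C(C)(C)C)c(C)c(C)c2O1)[Si](C)(C)C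
F3 | step 13 | tert-butyl-[[(2S)-2-[(3E,7E,11E)-4,8-dimethyl-12-(trimethylsilyl)trideca-3,7,11-trien-1-yl]-2,7,8-trimethyl-3,4-dihydro-2H-chromen-6-yl]oxy]dimethylsilane | C/C(=C\CC/C(C)=C/CC/C(C)=C/CC[C@@]1(C)CCc2cc(O[Si](C)(C)C(C)(C)C)c(C)c(C)c2O1)[Si](C)(C)C
F4 | step 13 | tert-butyl-[[(2S)-2-[(3E,7E,11E)-12-iodo-4,8-dimethyltrideca-3,7,11-trien-1-yl]-2,7,8-trimethyl-3,4-dihydro-2H-chromen-6-yl]oxy]dimethylsilane | I/C(C)=C/CC/C(C)=C/CC/C(C)=C/CC[C@@]1(C)CCc2cc(O[Si](C)(C)C(C)(C)C)c(C)c(C)c2O1
F5 | step 8 | (2S)-2-[(3E)-4,8-dimethylnona-3,7-dien-1-yl]-8a-methoxy-2,7,8-trimethyl-2,3,4,8a-tetrahydro-6H-chromen-6-one (both configurations at C8a) | CC(C)=CCC/C(C)=C/CC[C@@]1(C)CCC2=CC(=O)C(C)=C(C)C2(OC)O1
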